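**Strategy.** The flavone is cut through ring C at C3–C4 and O1–C8a, giving a gallate-derived ring B methyl ketone and 2,4,6-trifluorobenzoyl chloride. The plan exploits the fact that C5, C7 and C8a of ring A all lie ortho or para to the C4 carbonyl, so each of their C–O bonds can be made by displacing fluoride. In one pot the ketone enolate is C-acylated and the diketone enolate oxygen then closes ring C onto C8a. The precursor is 3,4-bis(benzyloxy)-5-(4-methoxybenzyloxy)acetophenone. Afterwards the C5 and C7 fluorides become 4-methoxybenzyl ethers, acid frees the 5-, 7- and 3'-hydroxyls, and sulfation followed by hydrogenolysis finishes.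

Key step: step 7

Remark on the chemistry: the target is drawn as the free bis(hydrogen sulfate); aryl hydrogen sulfates are only stable as salts, so 16 and 17 are made and kept as disodium salts and are written in the protonated form in which the target is given.

**Step 1**
Reactants: 1 methyl gallate
Product: 2 methyl 2-ethoxy-7-hydroxy-1,3-benzodioxole-5-carboxylate (racemic at the orthoester carbon)
Conditions: HC(OEt)3, Amberlyst 15 (cat.), toluene, reflux, removal of EtOH
Reagents that add atoms: triethyl orthoformate, CCOC(OCC)OCC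
Why: Acid-catalysed orthoester exchange closes a five-membered benzodioxole across two adjacent phenols, and because methyl gallate is symmetric either adjacent pair gives the same product with one outer hydroxyl left free; the orthoester carbon forms as a racemate and is deleted in step 3.

**Step 2**
Reactants: 2 methyl 2-ethoxy-7-hydroxy-1,3-benzodioxole-5-carboxylate
Product: 3 methyl 2-ethoxy-7-[(4-methoxybenzyl)oxy]-1,3-benzodioxole-5-carboxylate (racemic)
Conditions: 4-methoxybenzyl chloride, K2CO3, Bu4NI (cat.), DMF, rt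
Reagents that add atoms: 4-methoxybenzyl chloride, COc1ccc(CCl)cc1
Why: Williamson etherification of the only free phenol under carbonate base leaves the orthoester and methyl ester untouched, and the 4-methoxybenzyl ether is chosen because it survives the dilute acid of step 3 and later leaves in the same acid step as the ring A ethers.

**Step 3**
Reactants: 3 methyl 2-ethoxy-7-[(4-methoxybenzyl)oxy]-1,3-benzodioxole-5-carboxylate
Product: 4 methyl 3,4-dihydroxy-5-[(4-methoxybenzyl)oxy]benzoate
Conditions: p-TsOH·H2O (0.1 equiv), THF/H2O, rt; aq NaHCO3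
Reagents that add atoms: none
Why: Acid-catalysed hydrolysis of a cyclic orthoester is far faster than acidolysis of an aryl 4-methoxybenzyl ether or hydrolysis of the methyl ester, so catalytic acid at room temperature should free only the catechol.

**Step 4**
Reactants: 4 methyl 3,4-dihydroxy-5-[(4-methoxybenzyl)oxy]benzoate
Product: 5 methyl 3,4-bis(benzyloxy)-5-[(4-methoxybenzyl)oxy]benzoate
Conditions: BnBr (2.4 equiv), K2CO3, DMF, 60 °C
Reagents that add atoms: benzyl bromide, BrCc1ccccc1
Why: Double Williamson etherification of the catechol under standard carbonate conditions, with no competing site in the molecule.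

**Step 5**
Reactants: 5 methyl 3,4-bis(benzyloxy)-5-[(4-methoxybenzyl)oxy]benzoate
Product: 6 3,4-bis(benzyloxy)-N-methoxy-5-[(4-methoxybenzyl)oxy]-N-methylbenzamide
Conditions: MeNH(OMe)·HCl (1.5 equiv), iPrMgCl (3.0 equiv), THF, −20 to 0 °C
Reagents that add atoms: N,O-dimethylhydroxylamine hydrochloride, CNOC.Cl
Why: Direct aminolysis of the ester by the chloromagnesium amide of N,O-dimethylhydroxylamine (Weinreb amide formation), iPrMgCl being too hindered to add to the ester at this temperature.

**Step 6**
Reactants: 6 3,4-bis(benzyloxy)-N-methoxy-5-[(4-methoxybenzyl)oxy]-N-methylbenzamide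
Product: 7 1-{3,4-bis(benzyloxy)-5-[(4-methoxybenzyl)oxy]phenyl}ethan-1-one
Conditions: MeMgBr (1.5 equiv), THF, 0 °C; aq NH4Cl
Reagents that add atoms: methylmagnesium bromide, C[Mg]Br
Why: Weinreb ketone synthesis, in which the chelated tetrahedral magnesium adduct persists until work-up and so prevents a second addition.

**Step 7**
Reactants: 7 1-{3,4-bis(benzyloxy)-5-[(4-methoxybenzyl)oxy]phenyl}ethan-1-one; 8 2,4,6-trifluorobenzoyl chloride
Product: 11 2-{3,4-bis(benzyloxy)-5-[(4-methoxybenzyl)oxy]phenyl}-5,7-difluoro-4H-chromen-4-one, via lithium enolate of the acetophenone 9 (not isolated), via trifluorophenyl beta-diketone 10 (not isolated)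
Conditions: LiN(SiMe3)2 (2.1 equiv), THF, −78 °C; 8, −78 to 0 °C; then K2CO3, DMF, 50 °C, same pot
Reagents that add atoms: 2,4,6-trifluorobenzoyl chloride (8), O=C(Cl)c1c(F)cc(F)cc1F
Why: LiN(SiMe3)2 converts the ketone into lithium enolate 9, which attacks the acid chloride through carbon (C3–C4) and, after deprotonation by the second equivalent of base, gives the chelated enolate of diketone 10. On adding K2CO3 and DMF and warming, the enolate oxygen on the ring B side adds to a fluorine-bearing carbon ortho to the ketone and expels fluoride through a Meisenheimer intermediate stabilised by the C4 carbonyl and the two remaining fluorines (O1–C8a). The closest known reaction type is the one-pot C-acylation of ketone enolates by 2-fluorobenzoyl chlorides followed by intramolecular SNAr to chromones and flavones, which tolerates polyfluorinated aroyl chlorides. Ring C closes as a six-membered ring by intramolecular addition–elimination at a trigonal aromatic carbon, an unstrained and allowed closure. No stereocentre is formed. C- over O-acylation should be secured by the lithium counter-ion in THF at low temperature, and displacement of a single fluoride should be secured because the two ortho fluorides are equivalent, the intramolecular closure outruns any attack at the para fluoride, and no external oxygen nucleophile is present.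

**Step 8**
Reactants: 11 2-{3,4-bis(benzyloxy)-5-[(4-methoxybenzyl)oxy]phenyl}-5,7-difluoro-4H-chromen-4-one; 12 4-methoxybenzyl alcohol
Product: 14 2-{3,4-bis(benzyloxy)-5-[(4-methoxybenzyl)oxy]phenyl}-5,7-bis[(4-methoxybenzyl)oxy]-4H-chromen-4-one, via 5-fluoro-7-(4-methoxybenzyloxy) flavone 13 (not isolated)
Conditions: 12 (2.6 equiv), NaH (2.6 equiv), THF, 0 °C; then 11, THF/DMF, rt to 50 °C
Reagents that add atoms: 4-methoxybenzyl alcohol (12), COc1ccc(CO)cc1
Why: Two successive SNAr displacements by alkoxide, expected first at C7 (para to the C4 carbonyl) and then at C5 (ortho), each through a carbonyl-stabilised Meisenheimer intermediate; the order does not matter because excess alkoxide and gentle warming should carry both fluorides to the same product.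

**Step 9**
Reactants: 14 2-{3,4-bis(benzyloxy)-5-[(4-methoxybenzyl)oxy]phenyl}-5,7-bis[(4-methoxybenzyl)oxy]-4H-chromen-4-one
Product: 15 2-[3,4-bis(benzyloxy)-5-hydroxyphenyl]-5,7-dihydroxy-4H-chromen-4-one
Conditions: TFA/CH2Cl2 (1:9), anisole (10 equiv), 0 °C to rt
Reagents that add atoms: none
Why: Acidolysis of the three aryl 4-methoxybenzyl ethers through the stabilised 4-methoxybenzyl cation, which excess anisole traps by Friedel–Crafts alkylation before it can attack C6 or C8 of ring A, while the unactivated benzyl ethers should survive dilute TFA.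

**Step 10**
Reactants: 15 2-[3,4-bis(benzyloxy)-5-hydroxyphenyl]-5,7-dihydroxy-4H-chromen-4-one
Product: 16 2-[3,4-bis(benzyloxy)-5-(sulfooxy)phenyl]-5-hydroxy-4-oxo-4H-chromen-7-yl hydrogen sulfate (disodium salt)
Conditions: SO3·pyridine (6 equiv), pyridine, rt; aq NaHCO3; reversed-phase purification
Reagents that add atoms: sulfur trioxide pyridine complex, O=S(=O)([O-])[n+]1ccccc1
Why: O-sulfation of phenols by an amine–sulfur trioxide complex, in which the C5 hydroxyl is hydrogen-bonded to the C4 carbonyl and unreactive, so only the C7 and C3' hydroxyls should be sulfated.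

**Step 11**
Reactants: 16 2-[3,4-bis(benzyloxy)-5-(sulfooxy)phenyl]-5-hydroxy-4-oxo-4H-chromen-7-yl hydrogen sulfate (disodium salt)
Product: 17 tricetin 7,3'-disulfate, 2-[3,4-dihydroxy-5-(sulfooxy)phenyl]-5-hydroxy-4-oxo-4H-chromen-7-yl hydrogen sulfate (disodium salt)
Conditions: H2 (1 atm), Pd/C, MeOH/H2O, rt
Reagents that add atoms: none
Why: Catalytic hydrogenolysis of the two benzyl ethers at neutral pH, conditions under which aryl sulfate salts and the chromone C2=C3 bond are expected to persist.

**Compound list**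
1 | methyl gallate (methyl 3,4,5-trihydroxybenzoate) | COC(=O)c1cc(O)c(O)c(O)c1 | starting material
2 | methyl 2-ethoxy-7-hydroxy-1,3-benzodioxole-5-carboxylate (racemic) | CCOC1Oc2cc(C(=O)OC)cc(O)c2O1 | intermediate
3 | methyl 2-ethoxy-7-[(4-methoxybenzyl)oxy]-1,3-benzodioxole-5-carboxylate (racemic) | CCOC1Oc2cc(C(=O)OC)cc(OCc3ccc(OC)cc3)c2O1 | intermediate
4 | methyl 3,4-dihydroxy-5-[(4-methoxybenzyl)oxy]benzoate | COC(=O)c1cc(O)c(O)c(OCc2ccc(OC)cc2)c1 | intermediate
5 | methyl 3,4-bis(benzyloxy)-5-[(4-methoxybenzyl)oxy]benzoate | COC(=O)c1cc(OCc2ccccc2)c(OCc2ccccc2)c(OCc2ccc(OC)cc2)c1 | intermediate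
6 | 3,4-bis(benzyloxy)-N-methoxy-5-[(4-methoxybenzyl)oxy]-N-methylbenzamide | CON(C)C(=O)c1cc(OCc2ccccc2)c(OCc2ccccc2)c(OCc2ccc(OC)cc2)c1 | intermediate
7 | 1-{3,4-bis(benzyloxy)-5-[(4-methoxybenzyl)oxy]phenyl}ethan-1-one | CC(=O)c1cc(OCc2ccccc2)c(OCc2ccccc2)c(OCc2ccc(OC)cc2)c1 | intermediate
8 | 2,4,6-trifluorobenzoyl chloride | O=C(Cl)c1c(F)cc(F)cc1F | starting material
9 | lithium 1-{3,4-bis(benzyloxy)-5-[(4-methoxybenzyl)oxy]phenyl}ethen-1-olate | C=C(O[Li])c1cc(OCc2ccccc2)c(OCc2ccccc2)c(OCc2ccc(OC)cc2)c1 | intermediate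
10 | 1-{3,4-bis(benzyloxy)-5-[(4-methoxybenzyl)oxy]phenyl}-3-(2,4,6-trifluorophenyl)propane-1,3-dione (present as its enolate salt) | O=C(CC(=O)c1c(F)cc(F)cc1F)c1cc(OCc2ccccc2)c(OCc2ccccc2)c(OCc2ccc(OC)cc2)c1 | intermediate
11 | 2-{3,4-bis(benzyloxy)-5-[(4-methoxybenzyl)oxy]phenyl}-5,7-difluoro-4H-chromen-4-one | O=c1cc(-c2cc(OCc3ccccc3)c(OCc3ccccc3)c(OCc3ccc(OC)cc3)c2)oc2cc(F)cc(F)c12 | intermediate
12 | 4-methoxybenzyl alcohol | COc1ccc(CO)cc1 | starting material
13 | 2-{3,4-bis(benzyloxy)-5-[(4-methoxybenzyl)oxy]phenyl}-5-fluoro-7-[(4-methoxybenzyl)oxy]-4H-chromen-4-one | O=c1cc(-c2cc(OCc3ccccc3)c(OCc3ccccc3)c(OCc3ccc(OC)cc3)c2)oc2cc(OCc3ccc(OC)cc3)cc(F)c12 | intermediate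
14 | 2-{3,4-bis(benzyloxy)-5-[(4-methoxybenzyl)oxy]phenyl}-5,7-bis[(4-methoxybenzyl)oxy]-4H-chromen-4-one | O=c1cc(-c2cc(OCc3ccccc3)c(OCc3ccccc3)c(OCc3ccc(OC)cc3)c2)oc2cc(OCc3ccc(OC)cc3)cc(OCc3ccc(OC)cc3)c12 | intermediate
15 | 2-[3,4-bis(benzyloxy)-5-hydroxyphenyl]-5,7-dihydroxy-4H-chromen-4-one | O=c1cc(-c2cc(O)c(OCc3ccccc3)c(OCc3ccccc3)c2)oc2cc(O)cc(O)c12 | intermediate
16 | 2-[3,4-bis(benzyloxy)-5-(sulfooxy)phenyl]-5-hydroxy-4-oxo-4H-chromen-7-yl hydrogen sulfate | O=c1cc(-c2cc(OS(=O)(=O)O)c(OCc3ccccc3)c(OCc3ccccc3)c2)oc2cc(OS(=O)(=O)O)cc(O)c12 | intermediate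
17 | tricetin 7,3'-disulfate | O=c1cc(-c2cc(O)c(O)c(OS(=O)(=O)O)c2)oc2cc(OS(=O)(=O)O)cc(O)c12 | target

**Step count and risks**
Total step count: 11. Longest linear sequence: 11 steps, from 1 to 17.

Steps most likely to fail:

Step 7. The enolate may be acylated on oxygen or twice on carbon, or residual amide base may attack the fluoroarene before ring closure. The fallback sets out from 7 and makes the C3–C4 bond by aldol addition instead of acylation. The lithium enolate of 7 is added at −78 °C to commercial 2,4,6-trifluorobenzaldehyde to give 1-{3,4-bis(benzyloxy)-5-[(4-methoxybenzyl)oxy]phenyl}-3-hydroxy-3-(2,4,6-trifluorophenyl)propan-1-one F1. Dess–Martin periodinane then oxidises the carbinol to diketone 10, which is isolated and closed separately with K2CO3 in DMF. The fallback comes back to the route at 11.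

Step 8. The second fluoride may resist displacement once the first alkoxy group has deactivated ring A, or alkoxide may add at C2 and open ring C. The fallback sets out from ester 5 and takes the ring A oxygens from phloroglucinol chemistry instead of fluoride displacement. Commercial 2',4',6'-trihydroxyacetophenone is bis-alkylated (4-methoxybenzyl chloride, K2CO3, DMF; the chelated hydroxyl stays free) to 1-{2-hydroxy-4,6-bis[(4-methoxybenzyl)oxy]phenyl}ethan-1-one F2. Its dianion (LiN(SiMe3)2, THF) undergoes Claisen condensation with 5 to give 1-{3,4-bis(benzyloxy)-5-[(4-methoxybenzyl)oxy]phenyl}-3-{2-hydroxy-4,6-bis[(4-methoxybenzyl)oxy]phenyl}propane-1,3-dione F3. TFA with anisole in CH2Cl2 then removes the three 4-methoxybenzyl groups and cyclodehydrates the diketone. The fallback comes back to the route at 15.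

Step 10. Sulfation at the flanked C3' hydroxyl may stall, or sulfate may be lost during isolation of the very polar salt. The fallback sets out from 15 and carries the sulfates as neutral, chromatographable diesters. 2,2,2-Trichloroethyl chlorosulfate with Et3N and DMAP in THF should give 2-[3,4-bis(benzyloxy)-5-{[(2,2,2-trichloroethoxy)sulfonyl]oxy}phenyl]-5-hydroxy-4-oxo-4H-chromen-7-yl 2,2,2-trichloroethyl sulfate F4. Zn dust and HCO2NH4 in MeOH then remove both trichloroethyl groups by reductive elimination. The fallback comes back to the route at 16, before the hydrogenolysis of step 11.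

**Further compounds**
F1 | step 7 | 1-{3,4-bis(benzyloxy)-5-[(4-methoxybenzyl)oxy]phenyl}-3-hydroxy-3-(2,4,6-trifluorophenyl)propan-1-one (racemic) | O=C(CC(O)c1c(F)cc(F)cc1F)c1cc(OCc2ccccc2)c(OCc2ccccc2)c(OCc2ccc(OC)cc2)c1
F2 | step 8 | 1-{2-hydroxy-4,6-bis[(4-methoxybenzyl)oxy]phenyl}ethan-1-one | CC(=O)c1c(O)cc(OCc2ccc(OC)cc2)cc1OCc1ccc(OC)cc1
F3 | step 8 | 1-{3,4-bis(benzyloxy)-5-[(4-methoxybenzyl)oxy]phenyl}-3-{2-hydroxy-4,6-bis[(4-methoxybenzyl)oxy]phenyl}propane-1,3-dione | O=C(CC(=O)c1c(O)cc(OCc2ccc(OC)cc2)cc1OCc1ccc(OC)cc1)c1cc(OCc2ccccc2)c(OCc2ccccc2)c(OCc2ccc(OC)cc2)c1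
F4 | step 10 | 2-[3,4-bis(benzyloxy)-5-{[(2,2,2-trichloroethoxy)sulfonyl]oxy}phenyl]-5-hydroxy-4-oxo-4H-chromen-7-yl 2,2,2-trichloroethyl sulfate | O=c1cc(-c2cc(OS(=O)(=O)OCC(Cl)(Cl)Cl)c(OCc3ccccc3)c(OCc3ccccc3)c2)oc2cc(OS(=O)(=O)OCC(Cl)(Cl)Cl)cc(O)c12
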